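**Plan**

- Retrosynthesis: the ring B quinone is taken back to a hydroquinone masked as two benzyl ethers. Ring C is then cut at O1–C2 (oxa-Michael) and at C2–C3 (Knoevenagel), with a temporary tert-butyl ester on C3 that comes from Boc2O.
- The O1–C2 cut is available because C2 carries the ring oxygen O1 and lies β to the C4 aryl ketone. The opened ring A (2,6-dihydroxy-4-methoxy-3,5-dimethylbenzoyl) has two equivalent hydroxyls beside the acyl group, so either one closes to the same chromanone.
- Forward: rings A and B come from the starting materials. The ring A acetophenone is C-methylated, 4-O-methylated and C-carboxylated. The ring B aldehyde is made from methoxyhydroquinone and joined as the C2=C3 alkene. Ring C is closed, then ring B is debenzylated and oxidised.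
- Stereochemistry: the single stereocentre, C2 (S), is set in the ring closure by a cinchona-derived bifunctional thiourea. The later steps are neutral and do not touch it.

Key step: step 7

Assumption: the quinidine-derived thiourea is taken as the pseudoenantiomer that gives 2S. The sense of induction is to be checked on the first batch of 11 by circular dichroism, and the quinine-derived catalyst replaces it if the sense is opposite.

**Route**

Step 1
Reactants: 1 2,4,6-trihydroxyacetophenone
Product: 2 1-(2,4,6-trihydroxy-3,5-dimethylphenyl)ethanone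
Conditions: MeI (2.2 equiv), NaOMe (2.2 equiv), MeOH, 0 °C → reflux
Reagents that add atoms: iodomethane, CI
Why: Nuclear C-methylation of an acylphloroglucinol phenoxide at its two free ring carbons is a known alkylation, and holding base and MeI near two equivalents should limit geminal over-methylation.

Step 2
Reactants: 2 1-(2,4,6-trihydroxy-3,5-dimethylphenyl)ethanone
Product: 3 1-(2,6-dihydroxy-4-methoxy-3,5-dimethylphenyl)ethanone
Conditions: Me2SO4 (1.0 equiv), K2CO3 (1.0 equiv), acetone, rt
Reagents that add atoms: dimethyl sulfate, COS(=O)(=O)OC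
Why: Williamson O-methylation should go at the 4-hydroxyl, which is para to the acyl group and therefore the most acidic, while the two ortho hydroxyls are held back by hydrogen bonding to the carbonyl.

Step 3
Reactants: 3 1-(2,6-dihydroxy-4-methoxy-3,5-dimethylphenyl)ethanone
Product: 4 tert-butyl 3-(2,6-dihydroxy-4-methoxy-3,5-dimethylphenyl)-3-oxopropanoate
Conditions: LiN(SiMe3)2 (4.5 equiv), THF, −78 → −20 °C; Boc2O (1.1 equiv), −78 → 0 °C; aq. NH4Cl
Reagents that add atoms: di-tert-butyl dicarbonate, CC(C)(C)OC(=O)OC(=O)OC(C)(C)C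
Why: Claisen-type C-acylation of the lithium polyanion of a hydroxyacetophenone should take place at the enolate carbon, the most nucleophilic site, and any carbonate formed on a phenoxide can pass its acyl group to the enolate in a Baker–Venkataraman-like transfer.

Step 4
Reactants: 5 methoxyhydroquinone (2-methoxybenzene-1,4-diol)
Product: 6 1,4-bis(benzyloxy)-2-methoxybenzene
Conditions: BnBr (2.3 equiv), K2CO3 (2.5 equiv), DMF, rt → 50 °C, N2
Reagents that add atoms: benzyl bromide, BrCc1ccccc1
Why: Williamson ether synthesis on both phenols, run under nitrogen because the hydroquinone anion is sensitive to air.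

Step 5
Reactants: 6 1,4-bis(benzyloxy)-2-methoxybenzene
Product: 7 2,5-bis(benzyloxy)-4-methoxybenzaldehyde
Conditions: POCl3 (1.5 equiv), DMF, 0 → 70 °C; then H2O
Reagents that add atoms: N,N-dimethylformamide, CN(C)C=O; water, O
Why: Vilsmeier–Haack formylation of a 1,2,4-trialkoxybenzene should go at C5, para to the methoxy group and ortho to a benzyloxy group, as it does for 1,2,4-trimethoxybenzene.

Step 6
Reactants: 4 tert-butyl 3-(2,6-dihydroxy-4-methoxy-3,5-dimethylphenyl)-3-oxopropanoate; 7 2,5-bis(benzyloxy)-4-methoxybenzaldehyde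
Product: 8 tert-butyl (E)-3-[2,5-bis(benzyloxy)-4-methoxyphenyl]-2-(2,6-dihydroxy-4-methoxy-3,5-dimethylbenzoyl)acrylate
Conditions: piperidine (0.2 equiv), AcOH (0.2 equiv), 4 Å MS, toluene, rt → 40 °C
Reagents that add atoms: none
Why: Knoevenagel condensation of the active methylene with the aryl aldehyde through its iminium ion should give the alkylidene β-keto ester (the Z isomer is carried along), and the low temperature is meant to keep the phenols from adding to the new alkene before the chiral catalyst is present.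

Step 7
Reactants: 8 tert-butyl (E)-3-[2,5-bis(benzyloxy)-4-methoxyphenyl]-2-(2,6-dihydroxy-4-methoxy-3,5-dimethylbenzoyl)acrylate
Product: 11 (2S)-2-[2,5-bis(benzyloxy)-4-methoxyphenyl]-5-hydroxy-7-methoxy-6,8-dimethylchroman-4-one, via 3-tert-butoxycarbonyl flavanone 9 (not isolated), via flavanone-3-carboxylic acid 10 (not isolated)
Conditions: 1-[3,5-bis(trifluoromethyl)phenyl]-3-(9-deoxy-epi-quinidin-9-yl)thiourea (10 mol%), toluene, −25 °C; then TsOH·H2O (0.5 equiv), 70–80 °C
Reagents that add atoms: none
Why: The quinuclidine nitrogen of the catalyst acts as a general base on a phenol while the thiourea hydrogen-bonds the β-keto ester, and the phenol oxygen adds to the arylidene carbon to form O1–C2 in an intramolecular oxa-Michael addition that gives the 3-ester 9. The closest known reaction is the cinchona-thiourea cyclisation of 2-hydroxyphenyl alkylidene β-keto esters to 3-carboxylated flavanones, followed by acid decarboxylation in the same flask. Ring C closes in the 6-endo-trig mode. The new C2 centre is controlled by the catalyst, which exposes one face of the alkene in the doubly hydrogen-bonded complex, and the alkene isomers of 8 are expected to converge because alkylidene β-keto esters equilibrate under amine bases. Only enantioface selectivity is needed, because the two hydroxyls flanking the acyl group of ring A are equivalent and either closure gives the same product, the other hydroxyl ending as the chelated 5-OH. TsOH then cleaves the tert-butyl ester to acid 10 with loss of isobutene and the β-keto acid loses CO2, at the lowest temperature that allows this so that the electron-rich C2 aryl group does not promote acid ionisation of C2–O1.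

Step 8
Reactants: 11 (2S)-2-[2,5-bis(benzyloxy)-4-methoxyphenyl]-5-hydroxy-7-methoxy-6,8-dimethylchroman-4-one
Product: 12 (2S)-2-(2,5-dihydroxy-4-methoxyphenyl)-5-hydroxy-7-methoxy-6,8-dimethylchroman-4-one
Conditions: H2 (1 atm), 10% Pd/C, EtOAc, rt; filtered under Ar
Reagents that add atoms: none
Why: Catalytic hydrogenolysis should cleave the two primary benzyl aryl ethers much faster than the cyclic secondary benzylic C2–O1 bond or the chelated aryl ketone, as is usual for benzyl-protected flavanones, and the neutral medium leaves C2 untouched.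

Step 9
Reactants: 12 (2S)-2-(2,5-dihydroxy-4-methoxyphenyl)-5-hydroxy-7-methoxy-6,8-dimethylchroman-4-one
Product: 13 2-[(2S)-5-hydroxy-7-methoxy-6,8-dimethyl-4-oxochroman-2-yl]-5-methoxy-1,4-benzoquinone
Conditions: Ag2O (2.5 equiv), MgSO4, Et2O–CH2Cl2, rt, dark
Reagents that add atoms: none
Why: Two-electron oxidation of a para-hydroquinone to the 1,4-benzoquinone by Ag2O is fast and close to neutral, and it should leave the chelated acylphenol of ring A and the C2 centre alone.

**Compound list**

1 | 2,4,6-trihydroxyacetophenone | CC(=O)c1c(O)cc(O)cc1O | starting material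
2 | 1-(2,4,6-trihydroxy-3,5-dimethylphenyl)ethanone | CC(=O)c1c(O)c(C)c(O)c(C)c1O | intermediate
3 | 1-(2,6-dihydroxy-4-methoxy-3,5-dimethylphenyl)ethanone | CC(=O)c1c(O)c(C)c(OC)c(C)c1O | intermediate
4 | tert-butyl 3-(2,6-dihydroxy-4-methoxy-3,5-dimethylphenyl)-3-oxopropanoate | CC(C)(C)OC(=O)CC(=O)c1c(O)c(C)c(OC)c(C)c1O | intermediate
5 | methoxyhydroquinone (2-methoxybenzene-1,4-diol) | COc1cc(O)ccc1O | starting material
6 | 1,4-bis(benzyloxy)-2-methoxybenzene | COc1cc(OCc2ccccc2)ccc1OCc1ccccc1 | intermediate
7 | 2,5-bis(benzyloxy)-4-methoxybenzaldehyde | COc1cc(OCc2ccccc2)c(C=O)cc1OCc1ccccc1 | intermediate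
8 | tert-butyl (E)-3-[2,5-bis(benzyloxy)-4-methoxyphenyl]-2-(2,6-dihydroxy-4-methoxy-3,5-dimethylbenzoyl)acrylate | COc1cc(OCc2ccccc2)c(cc1OCc1ccccc1)/C=C(/C(=O)OC(C)(C)C)C(=O)c3c(O)c(C)c(OC)c(C)c3O | intermediate
9 | tert-butyl (2S)-2-[2,5-bis(benzyloxy)-4-methoxyphenyl]-5-hydroxy-7-methoxy-6,8-dimethyl-4-oxochromane-3-carboxylate (C3 epimers and enol form; not isolated) | COc1cc(OCc2ccccc2)c(cc1OCc1ccccc1)[C@@H]3C(C(=O)OC(C)(C)C)C(=O)c4c(O)c(C)c(OC)c(C)c4O3 | intermediate
10 | (2S)-2-[2,5-bis(benzyloxy)-4-methoxyphenyl]-5-hydroxy-7-methoxy-6,8-dimethyl-4-oxochromane-3-carboxylic acid (not isolated) | COc1cc(OCc2ccccc2)c(cc1OCc1ccccc1)[C@@H]3C(C(=O)O)C(=O)c4c(O)c(C)c(OC)c(C)c4O3 | intermediate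
11 | (2S)-2-[2,5-bis(benzyloxy)-4-methoxyphenyl]-5-hydroxy-7-methoxy-6,8-dimethylchroman-4-one | COc1cc(OCc2ccccc2)c(cc1OCc1ccccc1)[C@@H]3CC(=O)c4c(O)c(C)c(OC)c(C)c4O3 | intermediate
12 | (2S)-2-(2,5-dihydroxy-4-methoxyphenyl)-5-hydroxy-7-methoxy-6,8-dimethylchroman-4-one | COc1cc(O)c(cc1O)[C@@H]2CC(=O)c3c(O)c(C)c(OC)c(C)c3O2 | intermediate
13 | 2-[(2S)-5-hydroxy-7-methoxy-6,8-dimethyl-4-oxochroman-2-yl]-5-methoxy-1,4-benzoquinone | COC1=CC(=O)C([C@@H]2CC(=O)c3c(O)c(C)c(OC)c(C)c3O2)=CC1=O | target

**Count**

Total steps: 9. Longest linear sequence: 7 steps (steps 1, 2, 3, 6, 7, 8, 9, from 1); the ring B branch (steps 4 and 5) joins at step 6.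

**Steps most likely to fail**

Step 7. The enantioface discrimination may be poor, because the second, non-chelated phenol can close without the catalyst. The enantiomeric purity may also erode during the acidic decarboxylation through reversible ionisation of C2–O1, which the 2- and 4-alkoxy groups of ring B assist. The fallback forms the C2–aryl bond instead of O1–C2, by asymmetric 1,4-addition to a chromone, and avoids both the ester and the acid.
- Setting out from 3, condensation with N,N-dimethylformamide dimethyl acetal should give (E)-1-(2,6-dihydroxy-4-methoxy-3,5-dimethylphenyl)-3-(dimethylamino)prop-2-en-1-one F1.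
- Aqueous HCl should close F1 to 5-hydroxy-7-methoxy-6,8-dimethyl-4H-chromen-4-one F2.
- Setting out from 6, NBS bromination para to the methoxy group should give 1,4-bis(benzyloxy)-2-bromo-5-methoxybenzene F3.
- Bromine–lithium exchange with n-BuLi, B(OiPr)3 and hydrolysis should give [2,5-bis(benzyloxy)-4-methoxyphenyl]boronic acid F4.
- A Hayashi–Miyaura addition of F4 to F2 ([Rh(OH)(cod)]2 with the enantiomer of an electron-poor MeO-BIPHEP-type bisphosphine that leads to 2S, toluene–H2O) would give 11 directly, where the route is rejoined.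

Step 6. The electron-rich aldehyde may condense slowly. Under the amine–acid conditions the bis-phenolic alkylidene may also ring-close as it forms, which would deliver racemic material before the chiral catalyst is present. The fallback masks one of the two equivalent phenols, so that the condensation and the ring closure are run on a mono-phenol of the known substrate class.
- From 3, BnBr (1 equiv) and K2CO3 should give 1-[2-(benzyloxy)-6-hydroxy-4-methoxy-3,5-dimethylphenyl]ethanone F5, the remaining chelated hydroxyl resisting a second alkylation.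
- LiN(SiMe3)2 and Boc2O should give tert-butyl 3-[2-(benzyloxy)-6-hydroxy-4-methoxy-3,5-dimethylphenyl]-3-oxopropanoate F6.
- Knoevenagel condensation with 7 should give tert-butyl (E)-2-[2-(benzyloxy)-6-hydroxy-4-methoxy-3,5-dimethylbenzoyl]-3-[2,5-bis(benzyloxy)-4-methoxyphenyl]acrylate F7.
- The thiourea cyclisation with TsOH should pass through tert-butyl (2S)-5-(benzyloxy)-2-[2,5-bis(benzyloxy)-4-methoxyphenyl]-7-methoxy-6,8-dimethyl-4-oxochromane-3-carboxylate F8 and (2S)-5-(benzyloxy)-2-[2,5-bis(benzyloxy)-4-methoxyphenyl]-7-methoxy-6,8-dimethyl-4-oxochromane-3-carboxylic acid F9 to (2S)-5-(benzyloxy)-2-[2,5-bis(benzyloxy)-4-methoxyphenyl]-7-methoxy-6,8-dimethylchroman-4-one F10.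
- Hydrogenolysis of all three benzyl ethers (H2, Pd/C) rejoins the route at 12.

Step 3. The phenoxides of the trianion may be acylated in place of the enolate carbon, or a phenoxide may attack the new ester and close a 4-hydroxycoumarin. The fallback is protection, carboxylation and deprotection.
- From 3, excess BnBr with K2CO3 in DMF at 70 °C should give 1-[2,6-bis(benzyloxy)-4-methoxy-3,5-dimethylphenyl]ethanone F11.
- LiN(SiMe3)2 (2.2 equiv) and Boc2O should give tert-butyl 3-[2,6-bis(benzyloxy)-4-methoxy-3,5-dimethylphenyl]-3-oxopropanoate F12.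
- Hydrogenolysis (H2, Pd/C, EtOAc) returns to 4.

**Further compounds**

F1 | step 7 | (E)-1-(2,6-dihydroxy-4-methoxy-3,5-dimethylphenyl)-3-(dimethylamino)prop-2-en-1-one | CN(C)/C=C/C(=O)c1c(O)c(C)c(OC)c(C)c1O
F2 | step 7 | 5-hydroxy-7-methoxy-6,8-dimethyl-4H-chromen-4-one | O=C1C=COc2c(C)c(OC)c(C)c(O)c12
F3 | step 7 | 1,4-bis(benzyloxy)-2-bromo-5-methoxybenzene | COc1cc(OCc2ccccc2)c(Br)cc1OCc1ccccc1
F4 | step 7 | [2,5-bis(benzyloxy)-4-methoxyphenyl]boronic acid | COc1cc(OCc2ccccc2)c(B(O)O)cc1OCc1ccccc1
F5 | step 6 | 1-[2-(benzyloxy)-6-hydroxy-4-methoxy-3,5-dimethylphenyl]ethanone | CC(=O)c1c(O)c(C)c(OC)c(C)c1OCc1ccccc1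
F6 | step 6 | tert-butyl 3-[2-(benzyloxy)-6-hydroxy-4-methoxy-3,5-dimethylphenyl]-3-oxopropanoate | CC(C)(C)OC(=O)CC(=O)c1c(O)c(C)c(OC)c(C)c1OCc1ccccc1
F7 | step 6 | tert-butyl (E)-2-[2-(benzyloxy)-6-hydroxy-4-methoxy-3,5-dimethylbenzoyl]-3-[2,5-bis(benzyloxy)-4-methoxyphenyl]acrylate | COc1cc(OCc2ccccc2)c(cc1OCc1ccccc1)/C=C(/C(=O)OC(C)(C)C)C(=O)c1c(O)c(C)c(OC)c(C)c1OCc1ccccc1
F8 | step 6 | tert-butyl (2S)-5-(benzyloxy)-2-[2,5-bis(benzyloxy)-4-methoxyphenyl]-7-methoxy-6,8-dimethyl-4-oxochromane-3-carboxylate | COc1cc(OCc2ccccc2)c(cc1OCc1ccccc1)[C@@H]3C(C(=O)OC(C)(C)C)C(=O)c4c(OCc5ccccc5)c(C)c(OC)c(C)c4O3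
F9 | step 6 | (2S)-5-(benzyloxy)-2-[2,5-bis(benzyloxy)-4-methoxyphenyl]-7-methoxy-6,8-dimethyl-4-oxochromane-3-carboxylic acid | COc1cc(OCc2ccccc2)c(cc1OCc1ccccc1)[C@@H]3C(C(=O)O)C(=O)c4c(OCc5ccccc5)c(C)c(OC)c(C)c4O3
F10 | step 6 | (2S)-5-(benzyloxy)-2-[2,5-bis(benzyloxy)-4-methoxyphenyl]-7-methoxy-6,8-dimethylchroman-4-one | COc1cc(OCc2ccccc2)c(cc1OCc1ccccc1)[C@@H]3CC(=O)c4c(OCc5ccccc5)c(C)c(OC)c(C)c4O3
F11 | step 3 | 1-[2,6-bis(benzyloxy)-4-methoxy-3,5-dimethylphenyl]ethanone | CC(=O)c1c(OCc2ccccc2)c(C)c(OC)c(C)c1OCc1ccccc1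
F12 | step 3 | tert-butyl 3-[2,6-bis(benzyloxy)-4-methoxy-3,5-dimethylphenyl]-3-oxopropanoate | CC(C)(C)OC(=O)CC(=O)c1c(OCc2ccccc2)c(C)c(OC)c(C)c1OCc1ccccc1
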